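The pyranone ring is disconnected at its three bonds to the outside: C4a–C4, C4–C3 and O1–C2. In that ring the ketone carbon C4 is bonded on one side to the ring-fusion carbon C4a and on the other to the C3=C2 alkene whose C2 carries the C33 chain. C4 is therefore assigned to carbon monoxide, and C3, C2 and the chain to a C35 1-alkyne. One palladium-catalysed carbonylative alkynylation with ring closure in the same flask should build the whole pyranone ring and give the target directly. The aryl partner is unprotected 2-iodo-5-methoxyresorcinol; its two hydroxyls flank the iodide and are symmetry-equivalent, so closure through either gives the 5-hydroxy-7-methoxy pattern.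

Key step: step 7

Assumption: the side chain is read as unbranched n-tritriacontyl (33 carbons), and (5-chloropent-1-yn-1-yl)trimethylsilane is taken as a catalogue reagent.

Step 1
Reactants: 1 5-methoxyresorcinol (5-methoxybenzene-1,3-diol)
Product: 2 1-methoxy-3,5-bis(methoxymethoxy)benzene
Conditions: MOMCl (2.5 equiv), iPr2NEt (3 equiv), CH2Cl2, 0 °C → rt
Reagents that add atoms: chloromethyl methyl ether (MOMCl), COCCl
Why: Williamson-type O-alkylation of both phenols by the reactive α-chloro ether under amine base should give the bis-acetal, which is inert to organolithium reagents and serves as the directing group in the next step.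

Step 2
Reactants: 2 1-methoxy-3,5-bis(methoxymethoxy)benzene
Product: 4 2-iodo-5-methoxy-1,3-bis(methoxymethoxy)benzene, via aryllithium 3 (not isolated)
Conditions: n-BuLi (1.2 equiv), THF, 0 °C → rt; then I2, THF, −78 °C → rt
Reagents that add atoms: iodine, II
Why: Directed ortho-metalation should take place at the carbon flanked by the two chelating OMOM groups, the most acidic and best coordinated site, and iodine then traps the aryllithium at that carbon.

Step 3
Reactants: 4 2-iodo-5-methoxy-1,3-bis(methoxymethoxy)benzene
Product: 5 2-iodo-5-methoxybenzene-1,3-diol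
Conditions: 1 M HCl in MeOH, 40 °C, argon, exclusion of light
Reagents that add atoms: none
Why: Acid-catalysed transacetalisation with methanol cleaves both MOM ethers under conditions mild enough to leave the aryl iodide and the methyl ether intact; the diol is used promptly.

Step 4
Reactants: 6 triacontan-1-ol
Product: 7 1-bromotriacontane
Conditions: PPh3, CBr4, THF, 40 °C
Reagents that add atoms: carbon tetrabromide, BrC(Br)(Br)Br
Why: In this Appel reaction bromide displaces the alkoxyphosphonium group by SN2 at an unhindered primary carbon, and warm THF keeps the waxy alcohol in solution.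

Step 5
Reactants: 8 (5-chloropent-1-yn-1-yl)trimethylsilane; 7 1-bromotriacontane
Product: 10 trimethyl(pentatriacont-1-yn-1-yl)silane, via Grignard reagent 9 (not isolated)
Conditions: 8, Mg, BrCH2CH2Br (cat.), THF, reflux; then 7, Li2CuCl4 (3 mol %), THF–NMP, 20 → 40 °C
Reagents that add atoms: none
Why: Magnesium insertion into the primary chloride followed by copper-catalysed sp3–sp3 cross-coupling of the Grignard reagent with the primary bromide (Kochi coupling) should join the C5 and C30 pieces, the silyl cap removing the acidic alkyne hydrogen that would otherwise quench the organomagnesium.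

Step 6
Reactants: 10 trimethyl(pentatriacont-1-yn-1-yl)silane
Product: 11 pentatriacont-1-yne
Conditions: K2CO3 (0.5 equiv), MeOH–THF 1:3, 45 °C
Reagents that add atoms: none
Why: Methoxide-mediated protodesilylation cleaves only the C(sp)–Si bond, and the THF co-solvent keeps the long-chain substrate dissolved.

Step 7
Reactants: 5 2-iodo-5-methoxybenzene-1,3-diol; 11 pentatriacont-1-yne; 12 carbon monoxide
Product: 15 5-hydroxy-7-methoxy-2-tritriacontyl-4H-chromen-4-one (target), via ynone 13 (not isolated), via enaminone 14 (not isolated)
Conditions: PdCl2(dppf) (5 mol %), CO (20 bar), Et2NH–toluene 1:1, 120 °C, autoclave; 5 in slight excess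
Reagents that add atoms: none
Why: Pd(0) should insert into the C–I bond of 5, CO insertion gives the aroylpalladium iodide, and amine-assisted transfer of the alkynyl group of 11 with reductive elimination forms C4a–C4 and C4–C3 in ynone 13. Diethylamine then adds to the ynone to give enaminone 14, and an ortho hydroxyl attacks the amine-bearing carbon and expels the amine, forming O1–C2. The closest known reaction type is the palladium-catalysed carbonylative annulation of 2-iodophenols with terminal alkynes in diethylamine, established for both alkyl- and arylacetylenes. The pyranone ring closes in a net 6-endo sense by addition–elimination at C2, and no stereocentre is formed. The step needs chemoselectivity (carbonylative over direct alkynylation, secured by CO pressure) and ring-size selectivity (chromone over 5-exo aurone, secured by the enaminone relay, which makes C2 the only electrophilic carbon). No regiochemical choice arises because the two hydroxyls of 5 are equivalent by symmetry, and the one that does not close becomes the hydrogen-bonded C5–OH.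

Compound list
1 | 5-methoxyresorcinol (5-methoxybenzene-1,3-diol) | COc1cc(O)cc(O)c1 | starting material
2 | 1-methoxy-3,5-bis(methoxymethoxy)benzene | COCOc1cc(OC)cc(OCOC)c1 | intermediate
3 | [4-methoxy-2,6-bis(methoxymethoxy)phenyl]lithium | COCOc1cc(OC)cc(OCOC)c1[Li] | intermediate
4 | 2-iodo-5-methoxy-1,3-bis(methoxymethoxy)benzene | COCOc1cc(OC)cc(OCOC)c1I | intermediate
5 | 2-iodo-5-methoxybenzene-1,3-diol | COc1cc(O)c(I)c(O)c1 | intermediate
6 | triacontan-1-ol | CCCCCCCCCCCCCCCCCCCCCCCCCCCCCCO | starting material
7 | 1-bromotriacontane | CCCCCCCCCCCCCCCCCCCCCCCCCCCCCCBr | intermediate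
8 | (5-chloropent-1-yn-1-yl)trimethylsilane | C[Si](C)(C)C#CCCCCl | starting material
9 | [5-(trimethylsilyl)pent-4-yn-1-yl]magnesium chloride | C[Si](C)(C)C#CCCC[Mg]Cl | intermediate
10 | trimethyl(pentatriacont-1-yn-1-yl)silane | CCCCCCCCCCCCCCCCCCCCCCCCCCCCCCCCCC#C[Si](C)(C)C | intermediate
11 | pentatriacont-1-yne | CCCCCCCCCCCCCCCCCCCCCCCCCCCCCCCCCC#C | intermediate
12 | carbon monoxide | [C-]#[O+] | starting material
13 | 1-(2,6-dihydroxy-4-methoxyphenyl)hexatriacont-2-yn-1-one | CCCCCCCCCCCCCCCCCCCCCCCCCCCCCCCCCC#CC(=O)c1c(O)cc(OC)cc1O | intermediate
14 | (2E)-3-(diethylamino)-1-(2,6-dihydroxy-4-methoxyphenyl)hexatriacont-2-en-1-one (drawn as E; the geometry does not matter for ring closure) | COc1cc(O)c(C(=O)/C=C(/N(CC)CC)CCCCCCCCCCCCCCCCCCCCCCCCCCCCCCCCC)c(O)c1 | intermediate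
15 | 5-hydroxy-7-methoxy-2-tritriacontyl-4H-chromen-4-one | CCCCCCCCCCCCCCCCCCCCCCCCCCCCCCCCCc1cc(=O)c2c(O)cc(OC)cc2o1 | target

Total step count: 7. Longest linear sequence: 4 steps (1 → 2 → 3 → 7, or equally 4 → 5 → 6 → 7).

Steps most likely to fail

1. Step 7. Oxidative addition into the electron-rich, doubly ortho-flanked C–I bond may be slow. Hydrodeiodination, capture of the aroylpalladium species by the amine, or CO-free alkynylation followed by five-membered closure could then compete. The fallback avoids palladium; it sets out from 2 and 11 and returns at 15. Compound 2 is lithiated as in step 2 to aryllithium 3 and quenched with DMF to give 4-methoxy-2,6-bis(methoxymethoxy)benzaldehyde F1. Compound 11 is deprotonated with n-BuLi in THF to lithium pentatriacont-1-yn-1-ide F2, which adds to F1 to give racemic 1-[4-methoxy-2,6-bis(methoxymethoxy)phenyl]hexatriacont-2-yn-1-ol F3. MnO2 in CH2Cl2–THF oxidises the propargylic alcohol to 1-[4-methoxy-2,6-bis(methoxymethoxy)phenyl]hexatriacont-2-yn-1-one F4. Conjugate addition of Et2NH in EtOH–THF gives (2E)-3-(diethylamino)-1-[4-methoxy-2,6-bis(methoxymethoxy)phenyl]hexatriacont-2-en-1-one F5. HCl in MeOH–THF then removes both MOM groups, and the freed phenol closes the pyranone with loss of diethylamine to give 15.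

2. Step 5. Magnesium insertion into the primary chloride may stall, or the waxy bromide may come out of solution, so that homocoupling and reduction overtake the cross-coupling. The fallback sets out from 7 and returns at 11, bypassing step 6. Lithium pent-1-ynide (pent-1-yne, n-BuLi, THF–DMPU, 60 °C) is alkylated by 7 to give pentatriacont-4-yne F6. Potassium 3-aminopropylamide (KH, 1,3-diaminopropane, 55 °C) then isomerises the internal triple bond to the chain end (alkyne zipper reaction), where it is trapped as the terminal acetylide. Aqueous quench gives 11; either chain end gives the same 1-alkyne.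

3. Step 2. Metalation may occur partly at C4, between OMOM and OMe, or remain incomplete, so that an isomer mixture is carried into the deprotection, where acid-induced loss of iodine is a further hazard. The fallback sets out from 1 and returns at 5, bypassing steps 1–3. It is a direct electrophilic iodination of the free resorcinol with I2 and NaHCO3 in THF–H2O at 0 °C, the protocol that iodinates resorcinol and 5-alkylresorcinols between the two hydroxyls. The C2-symmetric product is told apart from the C4 isomer by its single aromatic proton signal and separated by crystallisation. It is not the main route because the position of iodination on this substrate is less assured than under directed metalation.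

Further compounds
F1 | step 7 | 4-methoxy-2,6-bis(methoxymethoxy)benzaldehyde | COCOc1cc(OC)cc(OCOC)c1C=O
F2 | step 7 | lithium pentatriacont-1-yn-1-ide | CCCCCCCCCCCCCCCCCCCCCCCCCCCCCCCCCC#C[Li]
F3 | step 7 | racemic 1-[4-methoxy-2,6-bis(methoxymethoxy)phenyl]hexatriacont-2-yn-1-ol | CCCCCCCCCCCCCCCCCCCCCCCCCCCCCCCCCC#CC(O)c1c(OCOC)cc(OC)cc1OCOC
F4 | step 7 | 1-[4-methoxy-2,6-bis(methoxymethoxy)phenyl]hexatriacont-2-yn-1-one | CCCCCCCCCCCCCCCCCCCCCCCCCCCCCCCCCC#CC(=O)c1c(OCOC)cc(OC)cc1OCOC
F5 | step 7 | (2E)-3-(diethylamino)-1-[4-methoxy-2,6-bis(methoxymethoxy)phenyl]hexatriacont-2-en-1-one | COCOc1cc(OC)cc(OCOC)c1C(=O)/C=C(/N(CC)CC)CCCCCCCCCCCCCCCCCCCCCCCCCCCCCCCCC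
F6 | step 5 | pentatriacont-4-yne | CCCC#CCCCCCCCCCCCCCCCCCCCCCCCCCCCCCCC
F0 | step 2 | none | none
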